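**Assumption:** carbon labels follow germacranolide numbering (C1 ketone, C2=C3 alkene, C4 methyl-bearing, C5 carbinol, C6 lactone O-bearing, C7, C8 angelate-bearing, C9 CH2, C10 acetoxy-bearing, C11=C13 methylene, C12 lactone carbonyl); the target is (4S,5S,6S,7R,8R,10S), 2E, with a (Z)-2-methylbut-2-enoate (angelate). TBS = tert-butyldimethylsilyl.

## Retrosynthetic overview

1. Target 32 ⇐ 29 by C1 oxidation, C10 acetylation and C5 desilylation; the ten-membered carbocycle (ring B) is closed last, at C1–C2, by intramolecular CrCl2/NiCl2 alkenyl iodide–aldehyde coupling.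
2. Seco-aldehyde 27 ⇐ 24 by angeloylation of C8–OH, acetonide removal and oxidation of C1.
3. 24 ⇐ stannane 23 + aldehyde 5: the new C7–C8 bond-forming step, which sets C7 and C8 and unveils the exocyclic methylene of the lactone (ring A).
4. 23 ⇐ lactone 8 (ring A and C6 from the chiral pool) by Marshall propargylation (C4, C5), hydrozirconation–iodination and selenoxide chemistry; 5 ⇐ (R)-2-methylglycidol (C10).
5. Ring order: ring A is present from the start of the west fragment; ring B is formed in step 17.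

## Route

Step 1
Reactants: 1 (R)-2-methylglycidol
Product: 2 (2S)-2-methylpent-4-ene-1,2-diol
Conditions: CH2=CHMgBr (2.5 equiv), CuI (10 mol %), THF, −20 °C; aq NH4Cl
Reagents that add atoms: vinylmagnesium bromide, C=C[Mg]Br
Why: Copper-catalysed Grignard opening (SN2) of the epoxide at its unhindered CH2 terminus leaves the quaternary carbinol carbon (future C10) untouched, so its configuration comes from the chiral pool (R becomes S only through CIP priorities).

Step 2
Reactants: 2 (2S)-2-methylpent-4-ene-1,2-diol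
Product: 3 (4S)-2,2,4-trimethyl-4-(prop-2-en-1-yl)-1,3-dioxolane
Conditions: Me2C(OMe)2, PPTS (cat.), CH2Cl2, rt
Reagents that add atoms: 2,2-dimethoxypropane, COC(C)(C)OC
Why: Acid-catalysed transketalisation closes the five-membered acetonide over the tertiary (C10) and primary (C1) hydroxyls.

Step 3
Reactants: 3 (4S)-2,2,4-trimethyl-4-(prop-2-en-1-yl)-1,3-dioxolane
Product: 5 2-[(4S)-2,2,4-trimethyl-1,3-dioxolan-4-yl]acetaldehyde, via secondary ozonide 4 (not isolated)
Conditions: O3, CH2Cl2, −78 °C; then PPh3, −78 °C → rt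
Reagents that add atoms: ozone, [O-][O+]=O
Why: Ozonolysis with reductive work-up cleaves the only alkene to the C8 aldehyde without touching C10.

Step 4
Reactants: 6 (R)-but-3-yn-2-ol
Product: 7 (R)-but-3-yn-2-yl methanesulfonate
Conditions: MsCl, Et3N, CH2Cl2, −78 °C
Reagents that add atoms: methanesulfonyl chloride, CS(=O)(=O)Cl
Why: O-Sulfonylation proceeds with retention and gives the propargylic electrophile for the Marshall reaction.

Step 5
Reactants: 8 (S)-5-(hydroxymethyl)dihydrofuran-2(3H)-one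
Product: 9 (S)-5-oxotetrahydrofuran-2-carbaldehyde
Conditions: Dess–Martin periodinane, CH2Cl2, rt; filtered, used at once
Reagents that add atoms: none
Why: Dess–Martin oxidation under non-aqueous, near-neutral conditions gives the labile α-acyloxy aldehyde without epimerising C6.

Step 6
Reactants: 9 (S)-5-oxotetrahydrofuran-2-carbaldehyde; 7 (R)-but-3-yn-2-yl methanesulfonate
Product: 11 (5S)-5-[(1S,2S)-1-hydroxy-2-methylbut-3-yn-1-yl]oxolan-2-one, via allenyl(ethyl)zinc 10 (not isolated)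
Conditions: Pd(OAc)2 (5 mol %), PPh3 (5 mol %), Et2Zn (3 equiv), THF, −78 → −20 °C
Reagents that add atoms: none
Why: Marshall propargylation: zerovalent palladium displaces the mesylate anti-SN2′, transmetalation gives the configurationally defined allenylzinc, and its cyclic SE2′ addition fixes C4 as S (reagent) and C5 as S (anti topology), overriding the weak Felkin bias of 9.

Step 7
Reactants: 11 (5S)-5-[(1S,2S)-1-hydroxy-2-methylbut-3-yn-1-yl]oxolan-2-one
Product: 12 (5S)-5-[(1S,2S)-1-(tert-butyldimethylsilyloxy)-2-methylbut-3-yn-1-yl]oxolan-2-one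
Conditions: TBSOTf, 2,6-lutidine, CH2Cl2, −78 → 0 °C
Reagents that add atoms: tert-butyldimethylsilyl triflate, CC(C)(C)[Si](C)(C)OS(=O)(=O)C(F)(F)F
Why: Silylation with the reactive triflate protects the hindered C5 hydroxyl under non-nucleophilic conditions that spare the lactone.

Step 8
Reactants: 12 (5S)-5-[(1S,2S)-1-(tert-butyldimethylsilyloxy)-2-methylbut-3-yn-1-yl]oxolan-2-one
Product: 14 (5S)-5-[(1S,2S,3E)-1-(tert-butyldimethylsilyloxy)-4-iodo-2-methylbut-3-en-1-yl]oxolan-2-one, via alkenylzirconocene chloride 13 (not isolated)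
Conditions: Cp2Zr(H)Cl (1.5 equiv), THF, rt, 30 min; then I2, 0 °C
Reagents that add atoms: iodine, [I][I]
Why: syn-Hydrozirconation places zirconium on the terminal carbon and iodinolysis goes with retention, giving the (E)-alkenyl iodide (C2=C3) faster than the hydride attacks the lactone.

Step 9
Reactants: 14 (5S)-5-[(1S,2S,3E)-1-(tert-butyldimethylsilyloxy)-4-iodo-2-methylbut-3-en-1-yl]oxolan-2-one
Product: 16 (3RS,5S)-5-[(1S,2S,3E)-1-(tert-butyldimethylsilyloxy)-4-iodo-2-methylbut-3-en-1-yl]-3-(phenylselanyl)oxolan-2-one, via lithium enolate 15 (not isolated)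
Conditions: LiN(iPr)2, THF, −78 °C; then PhSeBr
Reagents that add atoms: phenylselenyl bromide, Br[Se]c1ccccc1
Why: Kinetic enolisation of the lactone and α-selenenylation at C11 (the only enolisable position); the new centre is destroyed in the next step.

Step 10
Reactants: 16 (3RS,5S)-5-[(1S,2S,3E)-1-(tert-butyldimethylsilyloxy)-4-iodo-2-methylbut-3-en-1-yl]-3-(phenylselanyl)oxolan-2-one
Product: 20 (5S)-3-(hydroxymethyl)-5-[(1S,2S,3E)-1-(tert-butyldimethylsilyloxy)-4-iodo-2-methylbut-3-en-1-yl]furan-2(5H)-one, via lithium enolate 17 (not isolated), via hydroxymethyl selenide 18 (not isolated), via selenoxide 19 (not isolated)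
Conditions: LiN(iPr)2, THF, −78 °C; CH2O (gas); then 30% H2O2, pyridine, CH2Cl2, 0 °C → rt
Reagents that add atoms: formaldehyde, C=O
Why: Aldol addition of the α-seleno enolate to formaldehyde followed by selenoxide syn-elimination, which runs into the ring (C7–H) and not toward the carbinol carbon, gives the 3-(hydroxymethyl)butenolide.

Step 11
Reactants: 20 (5S)-3-(hydroxymethyl)-5-[(1S,2S,3E)-1-(tert-butyldimethylsilyloxy)-4-iodo-2-methylbut-3-en-1-yl]furan-2(5H)-one
Product: 21 (5S)-3-(bromomethyl)-5-[(1S,2S,3E)-1-(tert-butyldimethylsilyloxy)-4-iodo-2-methylbut-3-en-1-yl]furan-2(5H)-one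
Conditions: CBr4, PPh3, CH2Cl2, 0 °C
Reagents that add atoms: carbon tetrabromide, BrC(Br)(Br)Br
Why: Appel bromination of the primary allylic alcohol under neutral conditions that do not epimerise the γ-position (C6).

Step 12
Reactants: 21 (5S)-3-(bromomethyl)-5-[(1S,2S,3E)-1-(tert-butyldimethylsilyloxy)-4-iodo-2-methylbut-3-en-1-yl]furan-2(5H)-one
Product: 23 (5S)-5-[(1S,2S,3E)-1-(tert-butyldimethylsilyloxy)-4-iodo-2-methylbut-3-en-1-yl]-3-[(tributylstannyl)methyl]furan-2(5H)-one, via allylzinc bromide 22 (not isolated)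
Conditions: Zn dust, Bu3SnCl, THF, sonication, 0 °C → rt
Reagents that add atoms: tributyltin chloride, CCCC[Sn](Cl)(CCCC)CCCC
Why: Barbier-type zinc insertion into the allylic C–Br bond (the alkenyl iodide is inert to zinc dust) and trapping with Bu3SnCl gives the conjugated primary allylstannane, the thermodynamically preferred regioisomer.

Step 13
Reactants: 23 (5S)-5-[(1S,2S,3E)-1-(tert-butyldimethylsilyloxy)-4-iodo-2-methylbut-3-en-1-yl]-3-[(tributylstannyl)methyl]furan-2(5H)-one; 5 2-[(4S)-2,2,4-trimethyl-1,3-dioxolan-4-yl]acetaldehyde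
Product: 24 (4R,5S)-4-{(1R)-1-hydroxy-2-[(4S)-2,2,4-trimethyl-1,3-dioxolan-4-yl]ethyl}-5-[(1S,2S,3E)-1-(tert-butyldimethylsilyloxy)-4-iodo-2-methylbut-3-en-1-yl]-3-methylideneoxolan-2-one
Conditions: 5 (1.5 equiv), BF3·OEt2 (2 equiv), CH2Cl2, −78 → −40 °C; aq NaHCO3
Reagents that add atoms: none
Why: Proposed new method: BF3-promoted anti-SE2′ addition of a ring-locked 2-carbonyl allylstannane (a 3-(stannylmethyl)butenolide) to an aldehyde: C7 attacks the BF3-activated aldehyde on the face opposite the bulky C6 side chain (trans lactone, 7R), the open antiperiplanar transition state keeps the aldehyde substituent away from C6 and so gives the 7,8-syn (8R) carbinol, and loss of Bu3Sn+ from C13 moves the double bond into the exocyclic position; the closest known reactions are the syn-selective BF3-mediated additions of crotylstannanes to aldehydes and the Lewis-acid-mediated additions of acyclic 2-(alkoxycarbonyl)allylstannanes that give α-methylene-γ-butyrolactones.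

Step 14
Reactants: 24 (4R,5S)-4-{(1R)-1-hydroxy-2-[(4S)-2,2,4-trimethyl-1,3-dioxolan-4-yl]ethyl}-5-[(1S,2S,3E)-1-(tert-butyldimethylsilyloxy)-4-iodo-2-methylbut-3-en-1-yl]-3-methylideneoxolan-2-one
Product: 25 (4R,5S)-4-{(1R)-1-[(Z)-2-methylbut-2-enoyloxy]-2-[(4S)-2,2,4-trimethyl-1,3-dioxolan-4-yl]ethyl}-5-[(1S,2S,3E)-1-(tert-butyldimethylsilyloxy)-4-iodo-2-methylbut-3-en-1-yl]-3-methylideneoxolan-2-one
Conditions: angelic acid (3 equiv), 2,4,6-Cl3C6H2COCl, Et3N, PhMe, rt, 2 h; then 24, 80 °C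
Reagents that add atoms: angelic acid, C/C=C(/C)C(=O)O
Why: Yamaguchi-type mixed-anhydride esterification without DMAP acylates C8–OH with retention (acyl–O bond formation) and avoids angelate-to-tiglate isomerisation.

Step 15
Reactants: 25 (4R,5S)-4-{(1R)-1-[(Z)-2-methylbut-2-enoyloxy]-2-[(4S)-2,2,4-trimethyl-1,3-dioxolan-4-yl]ethyl}-5-[(1S,2S,3E)-1-(tert-butyldimethylsilyloxy)-4-iodo-2-methylbut-3-en-1-yl]-3-methylideneoxolan-2-one
Product: 26 (4R,5S)-4-{(1R,3S)-3,4-dihydroxy-3-methyl-1-[(Z)-2-methylbut-2-enoyloxy]butyl}-5-[(1S,2S,3E)-1-(tert-butyldimethylsilyloxy)-4-iodo-2-methylbut-3-en-1-yl]-3-methylideneoxolan-2-one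
Conditions: PPTS, MeOH, 45 °C
Reagents that add atoms: none
Why: Acid-catalysed transketalisation to methanol removes the acetonide while the hindered secondary TBS ether, the angelate and the lactone survive.

Step 16
Reactants: 26 (4R,5S)-4-{(1R,3S)-3,4-dihydroxy-3-methyl-1-[(Z)-2-methylbut-2-enoyloxy]butyl}-5-[(1S,2S,3E)-1-(tert-butyldimethylsilyloxy)-4-iodo-2-methylbut-3-en-1-yl]-3-methylideneoxolan-2-one
Product: 27 (4R,5S)-4-{(1R,3S)-3-hydroxy-3-methyl-1-[(Z)-2-methylbut-2-enoyloxy]-4-oxobutyl}-5-[(1S,2S,3E)-1-(tert-butyldimethylsilyloxy)-4-iodo-2-methylbut-3-en-1-yl]-3-methylideneoxolan-2-one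
Conditions: TEMPO (cat.), PhI(OAc)2, CH2Cl2, rt
Reagents that add atoms: none
Why: TEMPO/PhI(OAc)2 oxidation converts the primary C1 alcohol into the aldehyde and cannot oxidise the tertiary C10 carbinol.

Step 17
Reactants: 27 (4R,5S)-4-{(1R,3S)-3-hydroxy-3-methyl-1-[(Z)-2-methylbut-2-enoyloxy]-4-oxobutyl}-5-[(1S,2S,3E)-1-(tert-butyldimethylsilyloxy)-4-iodo-2-methylbut-3-en-1-yl]-3-methylideneoxolan-2-one
Product: 29 (1RS,4S,5S,6S,7R,8R,10S)-8-angeloyloxy-5-(tert-butyldimethylsilyloxy)-1,10-dihydroxygermacra-2E,11(13)-dien-12,6-olide, via alkenylchromium dichloride 28 (not isolated)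
Conditions: CrCl2 (12 equiv), NiCl2 (1 mol %), DMSO, rt, 0.002 M, slow addition
Reagents that add atoms: none
Why: Nozaki–Hiyama–Kishi macrocyclisation: nickel-catalysed formation of the alkenylchromium species with retention of the E geometry and its chemoselective addition to the aldehyde close ring B at C1–C2; the C1 epimers converge in step 18.

Step 18
Reactants: 29 (1RS,4S,5S,6S,7R,8R,10S)-8-angeloyloxy-5-(tert-butyldimethylsilyloxy)-1,10-dihydroxygermacra-2E,11(13)-dien-12,6-olide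
Product: 30 (4S,5S,6S,7R,8R,10S)-8-angeloyloxy-5-(tert-butyldimethylsilyloxy)-10-hydroxy-1-oxogermacra-2E,11(13)-dien-12,6-olide
Conditions: Dess–Martin periodinane, CH2Cl2, 0 °C → rt
Reagents that add atoms: none
Why: Dess–Martin oxidation of the secondary allylic alcohol gives the (E)-enone; the tertiary alcohol cannot be oxidised.

Step 19
Reactants: 30 (4S,5S,6S,7R,8R,10S)-8-angeloyloxy-5-(tert-butyldimethylsilyloxy)-10-hydroxy-1-oxogermacra-2E,11(13)-dien-12,6-olide
Product: 31 (4S,5S,6S,7R,8R,10S)-10-acetoxy-8-angeloyloxy-5-(tert-butyldimethylsilyloxy)-1-oxogermacra-2E,11(13)-dien-12,6-olide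
Conditions: Ac2O (10 equiv), Et3N, DMAP (1 equiv), CH2Cl2, rt
Reagents that add atoms: acetic anhydride, CC(=O)OC(C)=O
Why: DMAP-catalysed acyl transfer (Steglich-type acetylation) esterifies the only free hydroxyl, the tertiary α-ketol at C10, with retention.

Step 20
Reactants: 31 (4S,5S,6S,7R,8R,10S)-10-acetoxy-8-angeloyloxy-5-(tert-butyldimethylsilyloxy)-1-oxogermacra-2E,11(13)-dien-12,6-olide
Product: 32 (4S,5S,6S,7R,8R,10S)-10-acetoxy-8-angeloyloxy-5-hydroxy-1-oxogermacra-2E,11(13)-dien-12,6-olide (CNP0259154.2)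
Conditions: HF·pyridine, pyridine, THF, 0 °C → rt
Reagents that add atoms: none
Why: Fluoride-mediated desilylation under buffered, mildly acidic conditions frees C5–OH without touching the two esters, the enone or the α-methylene lactone.

## Compound list

1 | (R)-2-methylglycidol, (2R)-(2-methyloxiran-2-yl)methanol | C[C@@]1(CO)CO1 | starting material
2 | (2S)-2-methylpent-4-ene-1,2-diol | C=CC[C@](C)(O)CO | intermediate
3 | (4S)-2,2,4-trimethyl-4-(prop-2-en-1-yl)-1,3-dioxolane | C=CC[C@@]1(C)COC(C)(C)O1 | intermediate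
4 | secondary ozonide of 3, 3-{[(4S)-2,2,4-trimethyl-1,3-dioxolan-4-yl]methyl}-1,2,4-trioxolane (formed in the flask) | C1(C[C@@]2(C)COC(C)(C)O2)OCOO1 | intermediate
5 | 2-[(4S)-2,2,4-trimethyl-1,3-dioxolan-4-yl]acetaldehyde (C8, C9, C10, C14, C1) | O=CC[C@@]1(C)COC(C)(C)O1 | intermediate
6 | (R)-but-3-yn-2-ol | C#C[C@@H](C)O | starting material
7 | (R)-but-3-yn-2-yl methanesulfonate | C#C[C@@H](C)OS(C)(=O)=O | intermediate
8 | (S)-5-(hydroxymethyl)dihydrofuran-2(3H)-one | OC[C@@H]1CCC(=O)O1 | starting material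
9 | (S)-5-oxotetrahydrofuran-2-carbaldehyde | O=C[C@@H]1CCC(=O)O1 | intermediate
10 | (aS)-buta-1,2-dien-1-yl(ethyl)zinc, allene axis set by anti-SN2′ displacement (formed in the flask; the axis is not encoded in the SMILES) | CC[Zn]C=C=CC | intermediate
11 | (5S)-5-[(1S,2S)-1-hydroxy-2-methylbut-3-yn-1-yl]oxolan-2-one | C#C[C@H](C)[C@H](O)[C@@H]1CCC(=O)O1 | intermediate
12 | (5S)-5-[(1S,2S)-1-(tert-butyldimethylsilyloxy)-2-methylbut-3-yn-1-yl]oxolan-2-one | C#C[C@H](C)[C@H](O[Si](C)(C)C(C)(C)C)[C@@H]1CCC(=O)O1 | intermediate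
13 | (E)-alkenylzirconocene chloride from 12, zirconium on C2 (formed in the flask) | Cl[Zr](/C=C/[C@H](C)[C@H](O[Si](C)(C)C(C)(C)C)[C@@H]1CCC(=O)O1)(C2C=CC=C2)C3C=CC=C3 | intermediate
14 | (5S)-5-[(1S,2S,3E)-1-(tert-butyldimethylsilyloxy)-4-iodo-2-methylbut-3-en-1-yl]oxolan-2-one | I/C=C/[C@H](C)[C@H](O[Si](C)(C)C(C)(C)C)[C@@H]1CCC(=O)O1 | intermediate
15 | lithium enolate of 14 (formed in the flask) | I/C=C/[C@H](C)[C@H](O[Si](C)(C)C(C)(C)C)[C@@H]1CC=C(O[Li])O1 | intermediate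
16 | (3RS,5S)-5-[(1S,2S,3E)-1-(tert-butyldimethylsilyloxy)-4-iodo-2-methylbut-3-en-1-yl]-3-(phenylselanyl)oxolan-2-one | I/C=C/[C@H](C)[C@H](O[Si](C)(C)C(C)(C)C)[C@@H]1CC([Se]c2ccccc2)C(=O)O1 | intermediate
17 | lithium enolate of 16 (formed in the flask) | I/C=C/[C@H](C)[C@H](O[Si](C)(C)C(C)(C)C)[C@@H]1CC([Se]c2ccccc2)=C(O[Li])O1 | intermediate
18 | (3RS,5S)-3-(hydroxymethyl)-3-(phenylselanyl) analogue of 16 (formed in the flask) | I/C=C/[C@H](C)[C@H](O[Si](C)(C)C(C)(C)C)[C@@H]1CC(CO)([Se]c2ccccc2)C(=O)O1 | intermediate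
19 | selenoxide of 18 (formed in the flask) | I/C=C/[C@H](C)[C@H](O[Si](C)(C)C(C)(C)C)[C@@H]1CC(CO)([Se](=O)c2ccccc2)C(=O)O1 | intermediate
20 | (5S)-3-(hydroxymethyl)-5-[(1S,2S,3E)-1-(tert-butyldimethylsilyloxy)-4-iodo-2-methylbut-3-en-1-yl]furan-2(5H)-one | I/C=C/[C@H](C)[C@H](O[Si](C)(C)C(C)(C)C)[C@@H]1C=C(CO)C(=O)O1 | intermediate
21 | (5S)-3-(bromomethyl)-5-[(1S,2S,3E)-1-(tert-butyldimethylsilyloxy)-4-iodo-2-methylbut-3-en-1-yl]furan-2(5H)-one | I/C=C/[C@H](C)[C@H](O[Si](C)(C)C(C)(C)C)[C@@H]1C=C(CBr)C(=O)O1 | intermediate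
22 | allylzinc bromide from 21 (formed in the flask) | I/C=C/[C@H](C)[C@H](O[Si](C)(C)C(C)(C)C)[C@@H]1C=C(C[Zn]Br)C(=O)O1 | intermediate
23 | (5S)-5-[(1S,2S,3E)-1-(tert-butyldimethylsilyloxy)-4-iodo-2-methylbut-3-en-1-yl]-3-[(tributylstannyl)methyl]furan-2(5H)-one | I/C=C/[C@H](C)[C@H](O[Si](C)(C)C(C)(C)C)[C@@H]1C=C(C[Sn](CCCC)(CCCC)CCCC)C(=O)O1 | intermediate
24 | (4R,5S)-4-{(1R)-1-hydroxy-2-[(4S)-2,2,4-trimethyl-1,3-dioxolan-4-yl]ethyl}-5-[(1S,2S,3E)-1-(tert-butyldimethylsilyloxy)-4-iodo-2-methylbut-3-en-1-yl]-3-methylideneoxolan-2-one | C=C1C(=O)O[C@H]([C@@H](O[Si](C)(C)C(C)(C)C)[C@@H](C)/C=C/I)[C@H]1[C@H](O)C[C@@]2(C)COC(C)(C)O2 | intermediate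
25 | angelate of 24 at C8 | C=C1C(=O)O[C@H]([C@@H](O[Si](C)(C)C(C)(C)C)[C@@H](C)/C=C/I)[C@H]1[C@H](OC(=O)/C(C)=C\C)C[C@@]2(C)COC(C)(C)O2 | intermediate
26 | (4R,5S)-4-{(1R,3S)-3,4-dihydroxy-3-methyl-1-[(Z)-2-methylbut-2-enoyloxy]butyl}-5-[(1S,2S,3E)-1-(tert-butyldimethylsilyloxy)-4-iodo-2-methylbut-3-en-1-yl]-3-methylideneoxolan-2-one | C=C1C(=O)O[C@H]([C@@H](O[Si](C)(C)C(C)(C)C)[C@@H](C)/C=C/I)[C@H]1[C@H](OC(=O)/C(C)=C\C)C[C@](C)(O)CO | intermediate
27 | (4R,5S)-4-{(1R,3S)-3-hydroxy-3-methyl-1-[(Z)-2-methylbut-2-enoyloxy]-4-oxobutyl}-5-[(1S,2S,3E)-1-(tert-butyldimethylsilyloxy)-4-iodo-2-methylbut-3-en-1-yl]-3-methylideneoxolan-2-one | C=C1C(=O)O[C@H]([C@@H](O[Si](C)(C)C(C)(C)C)[C@@H](C)/C=C/I)[C@H]1[C@H](OC(=O)/C(C)=C\C)C[C@](C)(O)C=O | intermediate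
28 | (E)-alkenylchromium dichloride from 27, trivalent chromium on C2 (formed in the flask) | C=C1C(=O)O[C@H]([C@@H](O[Si](C)(C)C(C)(C)C)[C@@H](C)/C=C/[Cr](Cl)Cl)[C@H]1[C@H](OC(=O)/C(C)=C\C)C[C@](C)(O)C=O | intermediate
29 | (1RS,4S,5S,6S,7R,8R,10S)-8-angeloyloxy-5-(tert-butyldimethylsilyloxy)-1,10-dihydroxygermacra-2E,11(13)-dien-12,6-olide | C=C1C(=O)O[C@@H]2[C@@H](O[Si](C)(C)C(C)(C)C)[C@@H](C)/C=C/C(O)[C@@](C)(O)C[C@@H](OC(=O)/C(C)=C\C)[C@@H]12 | intermediate
30 | (4S,5S,6S,7R,8R,10S)-8-angeloyloxy-5-(tert-butyldimethylsilyloxy)-10-hydroxy-1-oxogermacra-2E,11(13)-dien-12,6-olide | C=C1C(=O)O[C@@H]2[C@@H](O[Si](C)(C)C(C)(C)C)[C@@H](C)/C=C/C(=O)[C@@](C)(O)C[C@@H](OC(=O)/C(C)=C\C)[C@@H]12 | intermediate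
31 | (4S,5S,6S,7R,8R,10S)-10-acetoxy-8-angeloyloxy-5-(tert-butyldimethylsilyloxy)-1-oxogermacra-2E,11(13)-dien-12,6-olide | C=C1C(=O)O[C@@H]2[C@@H](O[Si](C)(C)C(C)(C)C)[C@@H](C)/C=C/C(=O)[C@@](C)(OC(C)=O)C[C@@H](OC(=O)/C(C)=C\C)[C@@H]12 | intermediate
32 | (4S,5S,6S,7R,8R,10S)-10-acetoxy-8-angeloyloxy-5-hydroxy-1-oxogermacra-2E,11(13)-dien-12,6-olide (CNP0259154.2) | C=C1C(=O)O[C@@H]2[C@@H](O)[C@@H](C)/C=C/C(=O)[C@@](C)(OC(C)=O)C[C@@H](OC(=O)/C(C)=C\C)[C@@H]12 | target

## Step count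

Total steps: 20. Longest linear sequence: 16 steps (8 → 32, steps 5 to 20). The east aldehyde 5 takes 3 steps and the mesylate 7 takes 1 step.

## Three steps most likely to fail

**Step 13 (proposed new step).** The conjugated stannane may be too weak a nucleophile, may protodestannylate, or may give poor 7,8-syn selectivity. The fallback uses known chemistry and sets out from bromide 21 and aldehyde 5. They are coupled directly under Barbier conditions (Zn, THF/sat. aq NH4Cl, rt), the established 2-(alkoxycarbonyl)allylation of aldehydes with 3-(bromomethyl)furan-2(5H)-ones. The closed six-membered transition state of the ring-locked allylzinc still adds trans to the C6 side chain but is expected to give the 7,8-anti adduct, the C8-epimeric carbinol F1. Mitsunobu esterification of F1 with angelic acid (PPh3, DIAD, PhMe, 0 °C) inverts C8 and installs the angelate in one operation. The route is rejoined at 25.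

**Step 17 (ten-membered ring closure).** Ring strain may favour oligomers or simple reduction of the alkenyl iodide.

**Step 6 (Marshall propargylation).** The reagent must override the Felkin preference of the hydrate-prone aldehyde 9, so the anti,syn selectivity may be low. The fallback sets out from 9 and replaces propargylation by crotylboration and homologation. B-[(E)-but-2-enyl]diisopinocampheylborane is used as the antipode that attacks the Si face of 9 (from trans-but-2-ene, KOtBu, n-BuLi, Ipc2BOMe, BF3·OEt2; −78 °C; ethanolamine work-up). Its stronger reagent control gives the anti homoallylic alcohol F2. TBSOTf/2,6-lutidine gives the silyl ether F3. Cross-metathesis with vinylboronic acid pinacol ester (second-generation Grubbs catalyst, CH2Cl2, 40 °C) gives the (E)-alkenylboronate F4. Iododeboronation with retention (NaOH, I2, THF/H2O, 0 °C, then acidification to re-close the lactone) rejoins the route at 14.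

## Further compounds

F1 | step 13 | (4R,5S)-4-{(1S)-1-hydroxy-2-[(4S)-2,2,4-trimethyl-1,3-dioxolan-4-yl]ethyl}-5-[(1S,2S,3E)-1-(tert-butyldimethylsilyloxy)-4-iodo-2-methylbut-3-en-1-yl]-3-methylideneoxolan-2-one (C8 epimer of 24) | C=C1C(=O)O[C@H]([C@@H](O[Si](C)(C)C(C)(C)C)[C@@H](C)/C=C/I)[C@H]1[C@@H](O)C[C@@]2(C)COC(C)(C)O2
F2 | step 6 | (5S)-5-[(1S,2S)-1-hydroxy-2-methylbut-3-en-1-yl]oxolan-2-one | C=C[C@H](C)[C@H](O)[C@@H]1CCC(=O)O1
F3 | step 6 | (5S)-5-[(1S,2S)-1-(tert-butyldimethylsilyloxy)-2-methylbut-3-en-1-yl]oxolan-2-one | C=C[C@H](C)[C@H](O[Si](C)(C)C(C)(C)C)[C@@H]1CCC(=O)O1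
F4 | step 6 | (5S)-5-[(1S,2S,3E)-1-(tert-butyldimethylsilyloxy)-2-methyl-4-(4,4,5,5-tetramethyl-1,3,2-dioxaborolan-2-yl)but-3-en-1-yl]oxolan-2-one | CC1(C)OB(/C=C/[C@H](C)[C@H](O[Si](C)(C)C(C)(C)C)[C@@H]2CCC(=O)O2)OC1(C)C
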